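**Plan**

- Retrosynthetic cuts, in order: the C7=C11 alkene (back to an 11-hydroxy lactone), the C8–O ester bond (tiglate, with inversion at C8), the 11,13-diol (back to the exocyclic C11=C13 alkene), the four oxirane C–O bonds, the lactone C6–O bond with the oxygens at C8 and C12, and last the ring bond C6–C7 of the carbocycle.
- Feature that allows the last cut: the ten-membered ring C1–C10, with methyl groups on C4 and C10 and the three-carbon branch C11–C13 on C7, is a farnesyl chain folded head to tail, so farnesyl diphosphate already holds all fifteen skeletal carbons and both E-alkenes.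
- Forward order of rings: the ten-membered carbocycle closes first (enzymatic 1,10-cyclisation), the γ-lactone second (P450 oxidation at C12, C8 and C6, then lactonisation), the two oxiranes third (peracid).
- The lactone alkene is then moved from C11=C13 to C7=C11 by dihydroxylation, silylation, Mitsunobu tiglation, dehydration and desilylation; no carbon is added or lost after the cyclisation.
- Stereochemistry: the cyclase sets C7 (R); the P450 enzymes read that centre and set C6 (α-O) and C8 (β-OH); the crown conformation of the trans-lactone exposes one face of each ring alkene and sets C1, C10, C4 and C5; the Mitsunobu reaction inverts C8; C7 and the temporary centre C11 become sp2 at the end.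

Key step: step 3

Assumption: OsO4 is taken to add to the C11=C13 alkene from the α face, anti to the 8β-hydroxyl that lies over the β face of the lactone, so the 11-hydroxyl is α and syn to H-7; this centre is temporary and is erased in step 11.

**Route**

Step 1
Reactants: 1 (2E,6E)-farnesol
Product: 2 (2E,6E)-farnesyl chloride
Conditions: NCS, Me2S, CH2Cl2, −40 → 0 °C
Reagents that add atoms: N-chlorosuccinimide, O=C1CCC(=O)N1Cl
Why: Corey–Kim chlorination, in which chloride displaces the alkoxysulfonium group of the primary allylic alcohol in SN2 fashion, so neither allylic transposition nor loss of the 2E geometry is expected and no stereocentre is formed.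

Step 2
Reactants: 2 (2E,6E)-farnesyl chloride
Product: 3 (2E,6E)-farnesyl diphosphate (handled as the tris-ammonium salt, drawn as the free acid)
Conditions: (Bu4N)3HP2O7, MeCN, rt; cation exchange (NH4+ form); cellulose chromatography
Reagents that add atoms: tris(tetrabutylammonium) hydrogen diphosphate, CCCC[N+](CCCC)(CCCC)CCCC.CCCC[N+](CCCC)(CCCC)CCCC.CCCC[N+](CCCC)(CCCC)CCCC.OP(=O)([O-])OP(=O)([O-])[O-]
Why: SN2 displacement of a primary allylic chloride by the diphosphate anion in a dipolar aprotic solvent (standard allylic diphosphorylation), with the alkene geometry untouched.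

Step 3
Reactants: 3 (2E,6E)-farnesyl diphosphate
Product: 4 (+)-(R)-germacrene A (germacra-1(10)E,4E,11(13)-triene, H-7α)
Conditions: recombinant (+)-germacrene A synthase (e.g. LsGAS1 of Lactuca sativa, from E. coli), MgCl2, HEPES pH 7.2, DTT, pentane overlay, 30 °C; product kept cold and away from acid
Reagents that add atoms: none
Why: The synthase binds the diphosphate through three Mg2+ ions and ionises the C–O bond to the farnesyl allyl cation; the distal C10=C11 alkene of the chain (farnesyl numbering) attacks C1, which forms the germacrane C6–C7 bond, and the tertiary C11 cation loses a methyl proton to give the isopropenyl group. This is the native reaction of a class 1 sesquiterpene synthase, the enzymatic counterpart of a cation–olefin macrocyclisation. The single ring closes as a ten-membered carbocycle in a 1,10-closure in which the attacked alkene reacts in the exo (Markovnikov) sense, leaving the cation on the exocyclic carbon C11. The one new stereocentre, C7, is fixed as R because the active-site fold presents only one face of the distal alkene to C1. The step needs 1,10- over 1,11-closure, retention of both E-alkenes, and termination by proton loss instead of a second transannular cyclisation or water capture. The enzyme pocket secures this by holding the chain in one fold, excluding water and placing the departing diphosphate as base next to the C11 methyl, and the 2E geometry of 3 lets the ring close without prior isomerisation.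

Step 4
Reactants: 4 (+)-(R)-germacrene A
Product: 7 germacra-1(10),4,11(13)-trien-12-oic acid (germacrene A acid), via germacratrien-12-ol 5 (not isolated), via germacratrien-12-al 6 (not isolated)
Conditions: microsomes of S. cerevisiae WAT11 expressing germacrene A oxidase (CiGAO of Cichorium intybus) with the reductase ATR1, NADPH (cat.), D-glucose, glucose dehydrogenase, air, K2HPO4/KH2PO4 buffer pH 7.5, 30 °C
Reagents that add atoms: dioxygen, O=O
Why: Germacrene A oxidase is a cytochrome P450 that hydroxylates the allylic C12 methyl of the isopropenyl group and then oxidises the alcohol and the aldehyde at the same site (three successive P450 monooxygenations), leaving C7 and both ring alkenes untouched.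

Step 5
Reactants: 7 germacrene A acid
Product: 8 8β-hydroxygermacra-1(10),4,11(13)-trien-12-oic acid
Conditions: microsomes of S. cerevisiae WAT11 expressing CYP71BL1 (germacrene A acid 8β-hydroxylase of Helianthus annuus), NADPH (cat.), D-glucose, glucose dehydrogenase, air, K2HPO4/KH2PO4 buffer pH 7.5, 30 °C
Reagents that add atoms: dioxygen, O=O
Why: Regio- and stereospecific P450 C–H hydroxylation; the enzyme positions C8 of the (7R)-acid over the haem and delivers oxygen with retention to the β face, which sets C8 as 8β-OH.

Step 6
Reactants: 8 8β-hydroxygermacrene A acid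
Product: 10 eupatolide (8β-hydroxygermacra-1(10)E,4E,11(13)-trien-12,6α-olide), via 6α,8β-dihydroxy acid 9 (not isolated)
Conditions: microsomes of S. cerevisiae WAT11 expressing CYP71DD6 (eupatolide synthase of Helianthus annuus), NADPH (cat.), D-glucose, glucose dehydrogenase, air, K2HPO4/KH2PO4 buffer pH 7.5, 30 °C
Reagents that add atoms: dioxygen, O=O
Why: P450 hydroxylation of the allylic C6 position from the α face sets C6, and the resulting γ-hydroxy acid closes spontaneously onto C12 to the trans-fused 12,6α-lactone (5-exo-trig lactonisation), while the 8β-hydroxyl stays free.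

Step 7
Reactants: 10 eupatolide
Product: 11 1β,10α:4α,5β-diepoxy-8β-hydroxygermacr-11(13)-en-12,6α-olide
Conditions: mCPBA (2.3 equiv), NaHCO3 buffer, CH2Cl2, 0 °C
Reagents that add atoms: meta-chloroperbenzoic acid, O=C(OO)c1cccc(Cl)c1
Why: Prilezhaev epoxidation, which takes the two electron-rich trisubstituted ring alkenes and leaves the conjugated exocyclic methylene alone; in the crown conformation (C14 and C15 both on the β face) only the outer face of each E-alkene is open, which should give the 1β,10α- and 4α,5β-oxiranes and so set C1, C10, C4 and C5.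

Step 8
Reactants: 11 diepoxy-8β-hydroxy α-methylene lactone
Product: 12 1β,10α:4α,5β-diepoxy-8β,11α,13-trihydroxygermacran-12,6α-olide
Conditions: OsO4 (5 mol %), NMO, acetone/H2O 4:1, 0 °C → rt
Reagents that add atoms: N-methylmorpholine N-oxide, C[N+]1([O-])CCOCC1; water, O; OsO4 (catalytic oxygen carrier), O=[Os](=O)(=O)=O
Why: Upjohn dihydroxylation of the only alkene left in the molecule; the osmium reagent should approach anti to the 8β-hydroxyl (α face), placing the 11-hydroxyl syn to H-7 at a centre that is removed later.

Step 9
Reactants: 12 diepoxy triol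
Product: 13 13-O-(tert-butyldimethylsilyl) ether of 12 (8β-OH and 11α-OH free)
Conditions: TBSCl (1.1 equiv), imidazole, CH2Cl2/DMF, 0 °C
Reagents that add atoms: tert-butyldimethylsilyl chloride, CC(C)(C)[Si](C)(C)Cl
Why: Silyl ether formation that is selective for the primary 13-hydroxyl over the hindered secondary 8-hydroxyl and the tertiary 11-hydroxyl; no stereocentre changes.

Step 10
Reactants: 13 13-O-TBS diol; 14 tiglic acid ((E)-2-methylbut-2-enoic acid)
Product: 15 8α-tigloyloxy-11α-hydroxy-13-(tert-butyldimethylsilyloxy)-1β,10α:4α,5β-diepoxygermacran-12,6α-olide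
Conditions: PPh3, DIAD, toluene, 0 °C → rt
Reagents that add atoms: tiglic acid (14), C/C=C(\C)C(=O)O
Why: Mitsunobu esterification, in which tiglate displaces the oxyphosphonium group at C8 from the rear and so inverts 8β-OH to the 8α-ester of the target, while the tertiary 11-hydroxyl cannot be activated under these conditions.

Step 11
Reactants: 15 8α-tiglate 11α-hydroxy lactone
Product: 16 8α-tigloyloxy-13-(tert-butyldimethylsilyloxy)-1β,10α:4α,5β-diepoxygermacr-7(11)-en-12,6α-olide
Conditions: Burgess reagent (2 equiv), toluene, 50 °C
Reagents that add atoms: none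
Why: Burgess dehydration (syn elimination through the sulfamate ester of the tertiary alcohol), which should remove H-7, syn to the 11α-oxygen, and give the conjugated tetrasubstituted butenolide, because loss of a hydrogen from the silyloxy-bearing C13 would form a less substituted enol ether.

Step 12
Reactants: 16 13-O-TBS butenolide
Product: 17 8α-tigloyloxy-13-hydroxy-1β,10α:4α,5β-diepoxygermacr-7(11)-en-12,6α-olide (target)
Conditions: TBAF, AcOH (1:1), THF, 0 °C → rt
Reagents that add atoms: none
Why: Fluoride-induced cleavage of the silyl ether, buffered with acetic acid so that no free alkoxide can epimerise the γ-position C6 of the butenolide, shift the tiglate or open an oxirane.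

**Compound list**

1 | (2E,6E)-farnesol | CC(C)=CCC/C(C)=C/CC/C(C)=C/CO | starting material
2 | (2E,6E)-farnesyl chloride | CC(C)=CCC/C(C)=C/CC/C(C)=C/CCl | intermediate
3 | (2E,6E)-farnesyl diphosphate (tris-ammonium salt, drawn as free acid) | CC(C)=CCC/C(C)=C/CC/C(C)=C/COP(=O)(O)OP(=O)(O)O | intermediate
4 | (+)-(R)-germacrene A | CC(=C)[C@@H]1CC/C(C)=C/CC/C(C)=C/C1 | intermediate
5 | germacra-1(10),4,11(13)-trien-12-ol (not isolated) | C=C(CO)[C@@H]1CC/C(C)=C/CC/C(C)=C/C1 | intermediate
6 | germacra-1(10),4,11(13)-trien-12-al (not isolated) | C=C(C=O)[C@@H]1CC/C(C)=C/CC/C(C)=C/C1 | intermediate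
7 | germacra-1(10),4,11(13)-trien-12-oic acid (germacrene A acid) | C=C(C(=O)O)[C@@H]1CC/C(C)=C/CC/C(C)=C/C1 | intermediate
8 | 8β-hydroxygermacra-1(10),4,11(13)-trien-12-oic acid | C=C(C(=O)O)[C@@H]1[C@H](O)C/C(C)=C/CC/C(C)=C/C1 | intermediate
9 | 6α,8β-dihydroxygermacra-1(10),4,11(13)-trien-12-oic acid (not isolated) | C=C(C(=O)O)[C@@H]1[C@H](O)C/C(C)=C/CC/C(C)=C/[C@H]1O | intermediate
10 | eupatolide (8β-hydroxygermacra-1(10),4,11(13)-trien-12,6α-olide) | O[C@@H]1C/C(C)=C/CC/C(C)=C/[C@H]2OC(=O)C(=C)[C@H]12 | intermediate
11 | 1β,10α:4α,5β-diepoxy-8β-hydroxygermacr-11(13)-en-12,6α-olide | O[C@@H]1C[C@@]2(C)O[C@@H]2CC[C@@]2(C)O[C@@H]2[C@H]2OC(=O)C(=C)[C@H]12 | intermediate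
12 | 1β,10α:4α,5β-diepoxy-8β,11α,13-trihydroxygermacran-12,6α-olide | O[C@@H]1C[C@@]2(C)O[C@@H]2CC[C@@]2(C)O[C@@H]2[C@H]2OC(=O)[C@](O)(CO)[C@H]12 | intermediate
13 | 13-O-(tert-butyldimethylsilyl) ether of 12 | O[C@@H]1C[C@@]2(C)O[C@@H]2CC[C@@]2(C)O[C@@H]2[C@H]2OC(=O)[C@](O)(CO[Si](C)(C)C(C)(C)C)[C@H]12 | intermediate
14 | tiglic acid | C/C=C(\C)C(=O)O | starting material
15 | 8α-tigloyloxy-11α-hydroxy-13-(tert-butyldimethylsilyloxy)-1β,10α:4α,5β-diepoxygermacran-12,6α-olide | C/C=C(\C)C(=O)O[C@H]1C[C@@]2(C)O[C@@H]2CC[C@@]2(C)O[C@@H]2[C@H]2OC(=O)[C@](O)(CO[Si](C)(C)C(C)(C)C)[C@H]12 | intermediate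
16 | 8α-tigloyloxy-13-(tert-butyldimethylsilyloxy)-1β,10α:4α,5β-diepoxygermacr-7(11)-en-12,6α-olide | C/C=C(\C)C(=O)O[C@H]1C[C@@]2(C)O[C@@H]2CC[C@@]2(C)O[C@@H]2[C@H]2OC(=O)C(CO[Si](C)(C)C(C)(C)C)=C12 | intermediate
17 | 8α-tigloyloxy-13-hydroxy-1β,10α:4α,5β-diepoxygermacr-7(11)-en-12,6α-olide (CNP0111480.1) | C/C=C(\C)C(=O)O[C@H]1C[C@@]2(C)O[C@@H]2CC[C@@]2(C)O[C@@H]2[C@H]2OC(=O)C(CO)=C12 | target

**Step count**

Total: 12 steps. Longest linear sequence: 12 steps (1 → 17); tiglic acid 14 enters in step 10.

**Steps most likely to fail**

1. Step 11 (dehydration). The syn elimination may take a hydrogen from C13 and form the silyl enol ether, it may find no syn hydrogen at C7 if the dihydroxylation delivered the 11-hydroxyl to the β face, and warm Burgess reagent may attack an oxirane. The fallback removes the dependence on the C11 configuration and on the direction of elimination; it sets out from 15 and returns to the route at 17. Desilylation (TBAF/AcOH, THF) should give the 8α-tigloyloxy-11α,13-diol F1. Periodate cleavage (NaIO4, THF/H2O) should remove C13 and give the 13-nor α-keto lactone, which rests as its enol, the 11-hydroxy-7(11)-en-12,6α-olide F2. PhNTf2/Et3N in CH2Cl2 should convert it into the enol triflate F3. Stille coupling with (tributylstannyl)methanol (Pd(PPh3)4, LiCl, dioxane, 70 °C) should then install the hydroxymethyl group on C11 and give 17 directly.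

2. Step 10 (Mitsunobu inversion). C8 is a hindered secondary carbinol next to C7 and the quaternary C11, so the oxyphosphonium intermediate may eliminate toward C9, or the alcohol may be recovered or esterified with retention. The fallback separates activation from substitution; it sets out from 13 and returns at 15. Chloromethanesulfonyl chloride/pyridine (CH2Cl2, 0 °C) should give the 8β-chloromethanesulfonate F4. Heating it with cesium tiglate (from 14 and Cs2CO3) and 18-crown-6 in toluene at 80 °C should displace the sulfonate with inversion and give 15.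

3. Step 4 (threefold P450 oxidation). The hydrocarbon 4 is volatile, poorly soluble in buffer, prone to proton-induced transannular cyclisation and to Cope rearrangement on warming, and the oxidation may stall at 5 or 6 when turnover is low. The fallback changes the process so that 4 is never isolated: it sets out from 3 and returns at 7. The germacrene A synthase of step 3 and the oxidase microsomes of step 4, with the same NADPH-recycling system, are run together in one buffered vessel, so that 4 is oxidised as it leaves the cyclase and only the acid 7 is extracted at pH 7. No new compound arises.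

**Further compounds**

F1 | step 11 | 8α-tigloyloxy-11α,13-dihydroxy-1β,10α:4α,5β-diepoxygermacran-12,6α-olide | C/C=C(\C)C(=O)O[C@H]1C[C@@]2(C)O[C@@H]2CC[C@@]2(C)O[C@@H]2[C@H]2OC(=O)[C@](O)(CO)[C@H]12
F2 | step 11 | 8α-tigloyloxy-11-hydroxy-13-nor-1β,10α:4α,5β-diepoxygermacr-7(11)-en-12,6α-olide (enol of the α-keto lactone) | C/C=C(\C)C(=O)O[C@H]1C[C@@]2(C)O[C@@H]2CC[C@@]2(C)O[C@@H]2[C@H]2OC(=O)C(O)=C12
F3 | step 11 | 11-O-trifluoromethanesulfonate of F2 (enol triflate) | C/C=C(\C)C(=O)O[C@H]1C[C@@]2(C)O[C@@H]2CC[C@@]2(C)O[C@@H]2[C@H]2OC(=O)C(OS(=O)(=O)C(F)(F)F)=C12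
F4 | step 10 | 8β-chloromethanesulfonate of 13 | O=S(=O)(CCl)O[C@@H]1C[C@@]2(C)O[C@@H]2CC[C@@]2(C)O[C@@H]2[C@H]2OC(=O)[C@](O)(CO[Si](C)(C)C(C)(C)C)[C@H]12
F0 | step 4 | none | none
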